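## Retrosynthetic overview

1. The C13 methylene comes last, by α-methylenation of a C7–CH2–CHO unit. The C1–O ester bond is cut (Yamaguchi) to a decalin core alcohol and (2E,4E,6R,8S)-6,8-dimethyldeca-2,4-dienoic acid.
2. Core: the C7 two-carbon arm comes from α′-allylation of the enone and alkene cleavage; the 1β-OH from γ-oxidation of a dienol ether; C15 from one-carbon homologation of the C4 ketone of (S)-Wieland–Miescher ketone.
3. Ring order: ring A is the purchased 2-methylcyclohexane-1,3-dione; ring B is closed second by an organocatalytic Robinson annulation that sets C5.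
4. Acid: vinylogous Horner–Wadsworth–Emmons reaction of (2R,4S)-2,4-dimethylhexanal. C6′ is set by lipase desymmetrisation of a 1,3-diol diacetate, and C8′ by Ru-catalysed asymmetric hydrogenation of tiglic acid.

Assumption: the target is taken exactly as drawn (1β-acyloxy, 4β-CO2H, 5β-CH3, 7α-(1-formylvinyl); anti-dimethyl (6′R,8′S) chain); the core carries eremophilane numbering (C1–C5, C10 = ring A; C5–C10 = ring B; β = face of the C5 methyl) and the acyl chain primed numbers.

## Route

Step 1
Reactants: 1 2-methylcyclohexane-1,3-dione; 2 methyl vinyl ketone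
Product: 3 2-methyl-2-(3-oxobutyl)cyclohexane-1,3-dione
Conditions: Et3N (1 mol%), neat, rt
Reagents that add atoms: none
Why: Michael addition of the stabilised 1,3-dione enolate to the enone gives the prochiral triketone (no stereocentre yet).

Step 2
Reactants: 3 2-methyl-2-(3-oxobutyl)cyclohexane-1,3-dione
Product: 5 (S)-Wieland–Miescher ketone, via cis-fused bicyclic ketol 4 (not isolated)
Conditions: N-tosyl-(Sa)-binam-(S)-prolinamide (2 mol%), PhCO2H (1 mol%), neat, rt; recrystallise to >99% ee
Reagents that add atoms: none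
Why: Hajos–Parrish–Eder–Sauer–Wiechert reaction, in which the enamine of the side-chain ketone adds to one of the two enantiotopic ring carbonyls through a hydrogen-bonded transition state and the ketol dehydrates, so the (S)-proline-derived catalyst sets the quaternary C5 (8aS; (S)-proline in DMSO gives the same sense).

Step 3
Reactants: 5 (S)-Wieland–Miescher ketone
Product: 6 (S)-Wieland–Miescher ketone 8-(1,3-dithiolane)
Conditions: HSCH2CH2SH (1.05 equiv), TsOH·H2O, AcOH, rt
Reagents that add atoms: ethane-1,2-dithiol, SCCS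
Why: Acid-catalysed thioketalisation is chemoselective for the conjugated C8 carbonyl (allyl-stabilised thionium, no double-bond migration) over the neopentyl C4 ketone, which is thereby left free for homologation.

Step 4
Reactants: 6 (S)-Wieland–Miescher ketone 8-(1,3-dithiolane)
Product: 7 4-(methoxymethylidene) dithiolane (E/Z mixture)
Conditions: MeOCH2PPh3Cl (3 equiv), KN(SiMe3)2 (2.8 equiv), THF, 0 °C to rt
Reagents that add atoms: (methoxymethyl)triphenylphosphonium chloride, [Cl-].COC[P+](c1ccccc1)(c1ccccc1)c1ccccc1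
Why: Wittig methoxymethylenation of the only free ketone brings in the future C15 as an enol ether, with excess ylide compensating for competing enolisation of the hindered carbonyl.

Step 5
Reactants: 7 4-(methoxymethylidene) dithiolane
Product: 8 4β-formyl dithiolane
Conditions: 2 N HCl, THF, rt; then K2CO3, MeOH, rt
Reagents that add atoms: water, O
Why: Enol-ether hydrolysis protonates C4 from the α face (anti to the axial C5 methyl) and the base treatment then funnels any epimer to the equatorial 4β-aldehyde (cis to the C5 methyl), so C4 is set under combined kinetic and thermodynamic control.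

Step 6
Reactants: 8 4β-formyl dithiolane
Product: 9 4β-formyl enone
Conditions: Hg(ClO4)2·3H2O (2 equiv), CaCO3, THF/H2O 5:1, 0 °C to rt
Reagents that add atoms: water, O
Why: Thiophilic divalent mercury cleaves the dithiolane under buffered conditions (dethioketalisation) and returns the enone without touching the aldehyde or C4.

Step 7
Reactants: 9 4β-formyl enone
Product: 10 4β-carboxylic acid enone
Conditions: NaClO2, NaH2PO4, 2-methylbut-2-ene, t-BuOH/H2O, 0 °C to rt
Reagents that add atoms: sodium chlorite, [Na+].[O-]Cl=O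
Why: Pinnick oxidation converts the aldehyde to the acid chemoselectively (the enone is inert) and the buffered medium does not epimerise the hindered α-centre.

Step 8
Reactants: 10 4β-carboxylic acid enone
Product: 11 2-(trimethylsilyl)ethyl ester enone
Conditions: Me3SiCH2CH2OH, PPh3, DIAD, THF, 0 °C to rt
Reagents that add atoms: 2-(trimethylsilyl)ethanol, C[Si](C)(C)CCO
Why: Mitsunobu esterification uses the hindered acid as the nucleophile towards the activated primary alcohol, giving an ester that survives acid, peracid and enolate chemistry and is later removed by fluoride.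

Step 9
Reactants: 11 2-(trimethylsilyl)ethyl ester enone
Product: 12 8-ethoxy-8,1(10)-dienol ether
Conditions: HC(OEt)3 (3 equiv), TsOH·H2O (2 mol%), EtOH/THF, rt; Et3N quench, used crude
Reagents that add atoms: triethyl orthoformate, CCOC(OCC)OCC
Why: Acid-catalysed enol etherification gives the thermodynamic linear (heteroannular) dienol ether, as with steroidal 4-en-3-ones, which makes C1 the nucleophilic γ-carbon.

Step 10
Reactants: 12 8-ethoxy-8,1(10)-dienol ether
Product: 13 1β-hydroxy enone
Conditions: mCPBA (1.05 equiv), THF/H2O 9:1, −10 to 0 °C; NaHCO3 work-up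
Reagents that add atoms: mCPBA, OOC(=O)c1cccc(Cl)c1; water, O
Why: Vinylogous Rubottom-type oxidation in which the peracid attacks C1 along the axial trajectory on the β face (stereoelectronic control that keeps ring A chair-like, as in the 6β-hydroxylation of steroidal 3,5-dienol ethers) and hydrolysis of the oxocarbenium restores the enone, setting C1 as the axial 1β-alcohol.

Step 11
Reactants: 13 1β-hydroxy enone
Product: 14 1β-triethylsilyloxy enone
Conditions: Et3SiOTf, 2,6-lutidine, CH2Cl2, −78 °C
Reagents that add atoms: triethylsilyl trifluoromethanesulfonate, CC[Si](CC)(CC)OS(=O)(=O)C(F)(F)F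
Why: Silylation of the hindered axial allylic alcohol with the reactive silyl triflate protects it for the enolate step, and 2,6-lutidine at −78 °C does not enolise the enone.

Step 12
Reactants: 14 1β-triethylsilyloxy enone
Product: 16 7α-allyl enone, via lithium α′-enolate 15 (not isolated)
Conditions: LiN(iPr)2 (1.1 equiv), THF, −78 °C; allyl bromide (3 equiv), DMPU, −78 to −30 °C
Reagents that add atoms: allyl bromide, C=CCBr
Why: Kinetic deprotonation gives the cross-conjugated α′-enolate (ketone far more acidic than the hindered ester α-H), which is allylated on carbon anti to the axial C5 methyl; the 7α (equatorial) product is also the thermodynamic epimer.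

Step 13
Reactants: 16 7α-allyl enone
Product: 18 7α-(2-oxoethyl) enone, via vicinal diol 17 (not isolated)
Conditions: OsO4 (2 mol%), NaIO4 (4 equiv), 2,6-lutidine (2 equiv), dioxane/H2O 3:1, rt
Reagents that add atoms: osmium tetroxide, O=[Os](=O)(=O)=O (oxygen donor, re-formed by sodium periodate, [Na+].[O-]I(=O)(=O)=O)
Why: Lemieux–Johnson cleavage, in which the electron-rich terminal alkene is dihydroxylated much faster than the electron-poor trisubstituted enone alkene and periodate cleaves the diol to the C12 aldehyde.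

Step 14
Reactants: 18 7α-(2-oxoethyl) enone
Product: 19 1β-hydroxy 7α-(2,2-dimethoxyethyl) enone
Conditions: HC(OMe)3 (3 equiv), PPTS (0.2 equiv), MeOH, rt
Reagents that add atoms: trimethyl orthoformate, COC(OC)OC; methanol, CO
Why: Mild acid in methanol acetalises the aldehyde (not the conjugated ketone) and at the same time methanolyses the triethylsilyl ether, so the 1β-alcohol is freed for acylation while C12 stays masked and base-stable.

Step 15
Reactants: 20 tiglic acid
Product: 21 (S)-2-methylbutanoic acid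
Conditions: Ru(OAc)2[(S)-H8-BINAP] (0.5 mol%), H2 (1.5–4 atm), MeOH, 20 °C
Reagents that add atoms: none
Why: Noyori-type asymmetric hydrogenation of an α,β-unsaturated acid, in which the carboxylate-bound Ru hydride adds to one enantioface of the alkene and sets C8′ as (S) in about 97% ee.

Step 16
Reactants: 21 (S)-2-methylbutanoic acid
Product: 22 (S)-2-methylbutan-1-ol
Conditions: LiAlH4, Et2O, 0 °C to reflux
Reagents that add atoms: none
Why: Hydride reduction of the acid to the primary alcohol does not involve the stereocentre.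

Step 17
Reactants: 22 (S)-2-methylbutan-1-ol
Product: 23 (S)-2-methylbutyl 4-methylbenzenesulfonate
Conditions: TsCl, pyridine, 0 °C
Reagents that add atoms: 4-methylbenzenesulfonyl chloride, Cc1ccc(cc1)S(Cl)(=O)=O
Why: Sulfonylation turns the volatile alcohol into a non-volatile primary electrophile.

Step 18
Reactants: 23 (S)-2-methylbutyl 4-methylbenzenesulfonate; 24 dimethyl malonate
Product: 26 dimethyl 2-[(2S)-2-methylbutyl]propanedioate, via sodium dimethyl malonate 25 (not isolated)
Conditions: 24 (2.5 equiv), NaH (2.2 equiv), THF/DMF, 0 °C; then 23, NaI (10 mol%), 80 °C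
Reagents that add atoms: none
Why: Malonic ester alkylation (SN2 at the primary carbon, iodide-catalysed; excess malonate suppresses dialkylation) attaches the prochiral future C6′ without touching C8′.

Step 19
Reactants: 26 dimethyl 2-[(2S)-2-methylbutyl]propanedioate
Product: 27 2-[(2S)-2-methylbutyl]propane-1,3-diol
Conditions: LiAlH4, THF, 0 °C to reflux
Reagents that add atoms: none
Why: Reduction of both esters gives the 2-substituted 1,3-diol.

Step 20
Reactants: 27 2-[(2S)-2-methylbutyl]propane-1,3-diol
Product: 28 2-[(2S)-2-methylbutyl]propane-1,3-diyl diacetate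
Conditions: Ac2O, pyridine, DMAP (cat.), CH2Cl2, rt
Reagents that add atoms: acetic anhydride, CC(=O)OC(C)=O
Why: Exhaustive acetylation gives the diacetate needed for hydrolytic desymmetrisation.

Step 21
Reactants: 28 2-[(2S)-2-methylbutyl]propane-1,3-diyl diacetate
Product: 29 [(2S,4S)-2-(hydroxymethyl)-4-methylhexyl] acetate
Conditions: lipase (Burkholderia cepacia lipase, a triacylglycerol hydrolase), phosphate buffer (0.1 mol/L, pH 7.0)/i-Pr2O, 25 °C, pH-stat with NaOH, stopped just past one equivalent of base; cold extraction, used at once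
Reagents that add atoms: none
Why: Lipase-catalysed diastereotopic-group-selective ester hydrolysis, in which the enzyme cleaves the acetate of the arm that fits its fast-reacting primary-alcohol pocket (the (S)-2-methylalkanol-type preference of this lipase) to leave the (2S) monoacetate, and the minor wrong monoacetate is hydrolysed on faster to the diol, which sharpens the selectivity at C6′.

Step 22
Reactants: 29 [(2S,4S)-2-(hydroxymethyl)-4-methylhexyl] acetate
Product: 30 [(2R,4S)-4-methyl-2-(tosyloxymethyl)hexyl] acetate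
Conditions: TsCl, pyridine, CH2Cl2, 0 °C
Reagents that add atoms: 4-methylbenzenesulfonyl chloride, Cc1ccc(cc1)S(Cl)(=O)=O
Why: Immediate sulfonylation of the free arm locks the desymmetrised arm assignment before 1,3-acyl migration can epimerise C6′.

Step 23
Reactants: 30 [(2R,4S)-4-methyl-2-(tosyloxymethyl)hexyl] acetate
Product: 31 (2R,4S)-2,4-dimethylhexan-1-ol
Conditions: LiAlH4 (2 equiv), THF, 0 °C to rt
Reagents that add atoms: none
Why: Hydride SN2 displacement turns the tosylated arm into the C6′ methyl while the acetate arm is reduced to the carbinol, which gives the anti (2R,4S) array without touching either stereocentre.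

Step 24
Reactants: 31 (2R,4S)-2,4-dimethylhexan-1-ol
Product: 32 (2R,4S)-2,4-dimethylhexanal
Conditions: TEMPO (10 mol%), PhI(OAc)2 (1.1 equiv), CH2Cl2, rt; used crude
Reagents that add atoms: none
Why: Oxoammonium-catalysed oxidation stops at the aldehyde under non-basic conditions, so the α-stereocentre is not epimerised.

Step 25
Reactants: 32 (2R,4S)-2,4-dimethylhexanal; 33 triethyl 4-phosphonocrotonate
Product: 35 ethyl (2E,4E,6R,8S)-6,8-dimethyldeca-2,4-dienoate, via lithiated phosphonate 34 (not isolated)
Conditions: 33, LiN(SiMe3)2, THF, −78 °C; then 32, −78 to 0 °C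
Reagents that add atoms: none
Why: Vinylogous Horner–Wadsworth–Emmons olefination with the preformed stabilised anion gives the (2E,4E)-dienoate (E geometry from the reversible addition–elimination of a stabilised phosphonate) with no free base left to epimerise C6′.

Step 26
Reactants: 35 ethyl (2E,4E,6R,8S)-6,8-dimethyldeca-2,4-dienoate
Product: 36 (2E,4E,6R,8S)-6,8-dimethyldeca-2,4-dienoic acid
Conditions: LiOH·H2O, THF/MeOH/H2O, rt; then 1 N HCl
Reagents that add atoms: lithium hydroxide, [Li+].[OH-]
Why: Saponification of the unhindered ethyl ester gives the dienoic acid; C6′ is γ to the carbonyl through the diene and is not epimerised at rt.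

Step 27
Reactants: 19 1β-hydroxy 7α-(2,2-dimethoxyethyl) enone; 36 (2E,4E,6R,8S)-6,8-dimethyldeca-2,4-dienoic acid
Product: 38 1β-dienoate dimethyl acetal silylethyl ester, via mixed anhydride 37 (not isolated)
Conditions: 36, 2,4,6-Cl3C6H2COCl, Et3N, toluene, rt; then 19, DMAP, toluene, rt to 40 °C
Reagents that add atoms: none
Why: Yamaguchi esterification, in which DMAP turns the mixed anhydride into an acylpyridinium that acylates the hindered axial 1β-alcohol with retention at C1; the acetal and both esters are stable to the basic medium.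

Step 28
Reactants: 38 1β-dienoate dimethyl acetal silylethyl ester
Product: 40 1β-dienoate 12-aldehyde 15-acid, via dimethyl acetal acid 39 (not isolated)
Conditions: Bu4NF (3 equiv), AcOH (1.5 equiv), THF, 0 °C to rt; then 1 N HCl, THF/H2O, rt
Reagents that add atoms: water, O
Why: Fluoride attacks silicon and fragments the 2-(trimethylsilyl)ethyl ester (β-elimination of ethene) without hydrolytic conditions, sparing the dienoate, and dilute aqueous acid then hydrolyses the dimethyl acetal to the C12 aldehyde.

Step 29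
Reactants: 40 1β-dienoate 12-aldehyde 15-acid
Product: 41 CNP0137278.2
Conditions: 37% aq. HCHO (1.5 equiv), pyrrolidine (0.5 equiv; the substrate CO2H is the acid co-catalyst), i-PrOH, 40 °C, short reaction time
Reagents that add atoms: formaldehyde, C=O
Why: Amine-catalysed α-methylenation (Mannich condensation of the aldehyde enamine with formaldehyde, then β-elimination of the amine) installs C13 at the aldehyde α-carbon C11 only, and C7 stays as, or equilibrates to, the equatorial 7α epimer.

## Compound list

1 | 2-methylcyclohexane-1,3-dione | CC1C(=O)CCCC1=O | starting material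
2 | methyl vinyl ketone (but-3-en-2-one) | CC(=O)C=C | starting material
3 | 2-methyl-2-(3-oxobutyl)cyclohexane-1,3-dione | CC(=O)CCC1(C)C(=O)CCCC1=O | intermediate
4 | (4aS,8aS)-4a-hydroxy-8a-methyloctahydronaphthalene-1,6-dione (cis-fused ketol, OH cis to CH3) | C1C[C@@]2(C)[C@@](O)(CC1=O)CCCC2=O | intermediate
5 | (S)-Wieland–Miescher ketone, (8aS)-8a-methyl-3,4,8,8a-tetrahydronaphthalene-1,6(2H,7H)-dione | C1C[C@@]2(C)C(=CC1=O)CCCC2=O | intermediate
6 | (S)-Wieland–Miescher ketone 8-(1,3-dithiolane): spiro-dithiolane at the former enone carbonyl C8, 9(10)-ene kept, C4 ketone free | C1C[C@@]2(C)C(=CC13SCCS3)CCCC2=O | intermediate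
7 | 4-(methoxymethylidene) derivative of 6 (enol ether, E/Z mixture; 5-CH3 β) | C1C[C@@]2(C)C(=CC13SCCS3)CCCC2=COC | intermediate
8 | (4S,5R)-4β-formyl-5β-methyl 8-(1,3-dithiolane) (CHO equatorial, cis to 5-CH3) | C1C[C@@]2(C)C(=CC13SCCS3)CCC[C@@H]2C=O | intermediate
9 | (1S,8aR)-8a-methyl-6-oxo-1,2,3,4,6,7,8,8a-octahydronaphthalene-1-carbaldehyde (4β-formyl enone) | C1C[C@@]2(C)C(=CC1=O)CCC[C@@H]2C=O | intermediate
10 | (1S,8aR)-8a-methyl-6-oxo-1,2,3,4,6,7,8,8a-octahydronaphthalene-1-carboxylic acid | C1C[C@@]2(C)C(=CC1=O)CCC[C@@H]2C(=O)O | intermediate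
11 | 2-(trimethylsilyl)ethyl (1S,8aR)-8a-methyl-6-oxo-1,2,3,4,6,7,8,8a-octahydronaphthalene-1-carboxylate | C1C[C@@]2(C)C(=CC1=O)CCC[C@@H]2C(=O)OCC[Si](C)(C)C | intermediate
12 | 2-(trimethylsilyl)ethyl (1S,8aR)-6-ethoxy-8a-methyl-1,2,3,7,8,8a-hexahydronaphthalene-1-carboxylate (8-ethoxy-8,1(10)-diene) | C1C[C@@]2(C)C(C=C1OCC)=CCC[C@@H]2C(=O)OCC[Si](C)(C)C | intermediate
13 | 2-(trimethylsilyl)ethyl (1S,4R,8aR)-4-hydroxy-8a-methyl-6-oxo-1,2,3,4,6,7,8,8a-octahydronaphthalene-1-carboxylate (1β-OH, axial) | C1C[C@@]2(C)C(=CC1=O)[C@H](O)CC[C@@H]2C(=O)OCC[Si](C)(C)C | intermediate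
14 | 1β-triethylsilyl ether of 13 | C1C[C@@]2(C)C(=CC1=O)[C@H](O[Si](CC)(CC)CC)CC[C@@H]2C(=O)OCC[Si](C)(C)C | intermediate
15 | lithium α′-enolate of 14 (C7=C8–OLi, cross-conjugated with the 9(10)-ene) | C=1C[C@@]2(C)C(=CC=1O[Li])[C@H](O[Si](CC)(CC)CC)CC[C@@H]2C(=O)OCC[Si](C)(C)C | intermediate
16 | 7α-allyl derivative of 14 (allyl trans to the 5-CH3) | C=CC[C@@H]1C[C@@]2(C)C(=CC1=O)[C@H](O[Si](CC)(CC)CC)CC[C@@H]2C(=O)OCC[Si](C)(C)C | intermediate
17 | 7α-(2,3-dihydroxypropyl) derivative of 14 (both carbinol epimers) | OCC(O)C[C@@H]1C[C@@]2(C)C(=CC1=O)[C@H](O[Si](CC)(CC)CC)CC[C@@H]2C(=O)OCC[Si](C)(C)C | intermediate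
18 | 7α-(2-oxoethyl) derivative of 14 (C12 aldehyde) | O=CC[C@@H]1C[C@@]2(C)C(=CC1=O)[C@H](O[Si](CC)(CC)CC)CC[C@@H]2C(=O)OCC[Si](C)(C)C | intermediate
19 | 2-(trimethylsilyl)ethyl 7α-(2,2-dimethoxyethyl)-1β-hydroxy-5β-methyl-8-oxo-9(10)-ene-4β-carboxylate | COC(OC)C[C@@H]1C[C@@]2(C)C(=CC1=O)[C@H](O)CC[C@@H]2C(=O)OCC[Si](C)(C)C | intermediate
20 | tiglic acid, (E)-2-methylbut-2-enoic acid | C/C=C(\C)C(=O)O | starting material
21 | (S)-2-methylbutanoic acid | OC(=O)[C@@H](C)CC | intermediate
22 | (S)-2-methylbutan-1-ol | OC[C@@H](C)CC | intermediate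
23 | (S)-2-methylbutyl 4-methylbenzenesulfonate | Cc1ccc(cc1)S(=O)(=O)OC[C@@H](C)CC | intermediate
24 | dimethyl malonate | COC(=O)CC(=O)OC | starting material
25 | sodium dimethyl malonate | [Na+].COC(=O)[CH-]C(=O)OC | intermediate
26 | dimethyl 2-[(2S)-2-methylbutyl]propanedioate | COC(=O)C(C[C@@H](C)CC)C(=O)OC | intermediate
27 | 2-[(2S)-2-methylbutyl]propane-1,3-diol | OCC(CO)C[C@@H](C)CC | intermediate
28 | 2-[(2S)-2-methylbutyl]propane-1,3-diyl diacetate | CC(=O)OCC(COC(C)=O)C[C@@H](C)CC | intermediate
29 | [(2S,4S)-2-(hydroxymethyl)-4-methylhexyl] acetate | CC(=O)OC[C@H](CO)C[C@@H](C)CC | intermediate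
30 | [(2R,4S)-4-methyl-2-(tosyloxymethyl)hexyl] acetate | CC(=O)OC[C@H](COS(=O)(=O)c1ccc(C)cc1)C[C@@H](C)CC | intermediate
31 | (2R,4S)-2,4-dimethylhexan-1-ol | OC[C@H](C)C[C@@H](C)CC | intermediate
32 | (2R,4S)-2,4-dimethylhexanal | O=C[C@H](C)C[C@@H](C)CC | intermediate
33 | triethyl 4-phosphonocrotonate, ethyl (E)-4-(diethoxyphosphoryl)but-2-enoate | CCOC(=O)/C=C/CP(=O)(OCC)OCC | starting material
34 | lithium salt of the γ-deprotonated phosphonate 33 | [Li+].CCOC(=O)/C=C/[CH-]P(=O)(OCC)OCC | intermediate
35 | ethyl (2E,4E,6R,8S)-6,8-dimethyldeca-2,4-dienoate | CCOC(=O)/C=C/C=C/[C@H](C)C[C@@H](C)CC | intermediate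
36 | (2E,4E,6R,8S)-6,8-dimethyldeca-2,4-dienoic acid | OC(=O)/C=C/C=C/[C@H](C)C[C@@H](C)CC | intermediate
37 | (2E,4E,6R,8S)-6,8-dimethyldeca-2,4-dienoic 2,4,6-trichlorobenzoic anhydride | O=C(OC(=O)/C=C/C=C/[C@H](C)C[C@@H](C)CC)c1c(Cl)cc(Cl)cc1Cl | intermediate
38 | 2-(trimethylsilyl)ethyl 7α-(2,2-dimethoxyethyl)-1β-[(2E,4E,6R,8S)-6,8-dimethyldeca-2,4-dienoyloxy]-5β-methyl-8-oxo-9(10)-ene-4β-carboxylate | COC(OC)C[C@@H]1C[C@@]2(C)C(=CC1=O)[C@H](OC(=O)/C=C/C=C/[C@H](C)C[C@@H](C)CC)CC[C@@H]2C(=O)OCC[Si](C)(C)C | intermediate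
39 | free 4β-carboxylic acid of 38 (dimethyl acetal intact) | COC(OC)C[C@@H]1C[C@@]2(C)C(=CC1=O)[C@H](OC(=O)/C=C/C=C/[C@H](C)C[C@@H](C)CC)CC[C@@H]2C(=O)O | intermediate
40 | 1β-[(2E,4E,6R,8S)-6,8-dimethyldeca-2,4-dienoyloxy]-5β-methyl-8-oxo-7α-(2-oxoethyl)-9(10)-ene-4β-carboxylic acid | O=CC[C@@H]1C[C@@]2(C)C(=CC1=O)[C@H](OC(=O)/C=C/C=C/[C@H](C)C[C@@H](C)CC)CC[C@@H]2C(=O)O | intermediate
41 | CNP0137278.2, (1R,4S,5R,7S)-1-[(2E,4E,6R,8S)-6,8-dimethyldeca-2,4-dienoyloxy]-8,12-dioxoeremophila-9,11(13)-dien-15-oic acid | C=C(C=O)[C@@H]1C[C@@]2(C)C(=CC1=O)[C@H](OC(=O)/C=C/C=C/[C@H](C)C[C@@H](C)CC)CC[C@@H]2C(=O)O | target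

## Step count and weak points

Total step count: 29.
Longest linear sequence: 17 steps (steps 1–14, then 27–29); the acid branch is 12 steps (15–26) before the coupling.

**Step 10 (γ-hydroxylation; risk: the equatorial 1α-alcohol forms as the main product or as an inseparable mixture).** This fallback sets out from 12 and comes back at 13. The same peracid oxidation of 12 is worked up to collect the equatorial epimer, the 1α-alcohol F1. Mitsunobu reaction of F1 with 4-nitrobenzoic acid (PPh3, DIAD, THF, 0 °C) inverts the allylic carbinol by SN2 to the 1β-(4-nitrobenzoate) F2. Mild methanolysis (K2CO3, MeOH, 0 °C) then gives 13, so both epimers of the oxidation converge.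

**Step 21 (lipase hydrolysis; risks: moderate selectivity on this substrate and acyl migration in water).** This fallback sets out from 27 and comes back at 31. The same lipase is used in acylation mode in dry solvent (vinyl acetate, i-Pr2O, immobilised enzyme), where no migration occurs. It acetylates the arm it prefers and gives the C2-epimeric monoacetate F3. The arms are then exchanged chemically:
- dihydropyran/PPTS gives the tetrahydropyranyl ether acetate F4;
- K2CO3/MeOH gives the alcohol F5;
- TsCl/pyridine gives the tosylate F6;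
- LiAlH4 gives the tetrahydropyranyl ether F7 of the (2R,4S)-alcohol;
- TsOH/MeOH releases 31.

**Step 29 (final methylenation; risks: slow turnover with the free acid, or amine-induced isomerisation to the conjugated 7(11)-ene).** This fallback sets out from 40 and comes back at 41. It uses a stoichiometric Mannich–elimination sequence in place of the catalytic condensation. Compound 40 with dimethylmethyleneammonium iodide and Et3N (2.2 equiv) in CH2Cl2 at 0 °C to rt gives the Mannich base F8. F8 loses dimethylamine on silica gel (or after N-methylation with MeI and a NaHCO3 wash) to give 41 without prolonged exposure to a secondary amine.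

Further compounds
F1 | step 10 | 2-(trimethylsilyl)ethyl (1S,4S,8aR)-4-hydroxy-8a-methyl-6-oxo-1,2,3,4,6,7,8,8a-octahydronaphthalene-1-carboxylate (1α-alcohol, C1 epimer of 13) | C1C[C@@]2(C)C(=CC1=O)[C@@H](O)CC[C@@H]2C(=O)OCC[Si](C)(C)C
F2 | step 10 | 2-(trimethylsilyl)ethyl (1S,4R,8aR)-8a-methyl-4-[(4-nitrobenzoyl)oxy]-6-oxo-1,2,3,4,6,7,8,8a-octahydronaphthalene-1-carboxylate (1β-(4-nitrobenzoate)) | C1C[C@@]2(C)C(=CC1=O)[C@H](OC(=O)c1ccc(cc1)[N+](=O)[O-])CC[C@@H]2C(=O)OCC[Si](C)(C)C
F3 | step 21 | [(2R,4S)-2-(hydroxymethyl)-4-methylhexyl] acetate | CC(=O)OC[C@@H](CO)C[C@@H](C)CC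
F4 | step 21 | [(2R,4S)-4-methyl-2-(tetrahydro-2H-pyran-2-yloxymethyl)hexyl] acetate (acetal epimers) | CC(=O)OC[C@@H](COC1CCCCO1)C[C@@H](C)CC
F5 | step 21 | (2S,4S)-4-methyl-2-(tetrahydro-2H-pyran-2-yloxymethyl)hexan-1-ol (acetal epimers) | OC[C@@H](COC1CCCCO1)C[C@@H](C)CC
F6 | step 21 | (2R,4S)-4-methyl-2-(tetrahydro-2H-pyran-2-yloxymethyl)hexyl 4-methylbenzenesulfonate (acetal epimers) | Cc1ccc(cc1)S(=O)(=O)OC[C@@H](COC1CCCCO1)C[C@@H](C)CC
F7 | step 21 | 2-{[(2R,4S)-2,4-dimethylhexyl]oxy}tetrahydro-2H-pyran (acetal epimers) | C[C@@H](COC1CCCCO1)C[C@@H](C)CC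
F8 | step 29 | Mannich base of 40, 11-[(dimethylamino)methyl] derivative (C11 epimers) | O=CC(CN(C)C)[C@@H]1C[C@@]2(C)C(=CC1=O)[C@H](OC(=O)/C=C/C=C/[C@H](C)C[C@@H](C)CC)CC[C@@H]2C(=O)O
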